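Ring A is the quinone C1(=O)–C2(OMe)=C3H–C4(=O), ring B is C4a, C5–H, C6–OMe, C7–H, C8–aryl, C8a, and ring C is 3,4-dimethoxyphenyl; atoms carry target numbering throughout.
Enabling feature: the neighbouring ring B carbons C4a and C8a each carry one carbonyl carbon of ring A (C4 and C1), so ring A maps onto furan added across a C4a≡C8a aryne.
Retrosynthetic cuts, in order: C1=O (para-oxidation of a C4 naphthol), C2–O (C–H borylation/oxidation), C1–C8a and C4–C4a together (aryne [4+2]), C8–C1' (Suzuki–Miyaura).
Forward: rings B and C are joined first, ring A is closed on the biaryl as an oxygen-bridged ring, the bridge is opened to the C4 naphthol, then C2 and finally C1 are oxygenated.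
Regiocontrol: C6–OMe (para to C8a) steers the bridge opening so that oxygen stays on C4, after which C2–H is the only C–H without an ortho or peri neighbour.
Stereochemistry: the target is achiral; the two bridgehead centres of the cycloadduct are cis by geometry, racemic, and are erased on aromatisation.

Key step: step 2

Assumption: 4-bromo-3-iodoanisole, (3,4-dimethoxyphenyl)boronic acid and furan are catalogue compounds; compound names carry their own IUPAC locants, atom labels in the text are those of the target.

Step 1
Reactants: 1 4-bromo-3-iodoanisole; 2 (3,4-dimethoxyphenyl)boronic acid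
Product: 3 2-bromo-3',4',5-trimethoxybiphenyl
Conditions: Pd(PPh3)4 (3 mol %), Na2CO3 (2 M aq), toluene/EtOH, 80 °C
Reagents that add atoms: none
Why: Suzuki–Miyaura coupling in which zerovalent palladium inserts far faster into the carbon–iodine bond than into the neighbouring carbon–bromine bond, so one equivalent of 2 should couple at iodine only and keep the bromide for aryne generation.

Step 2
Reactants: 3 2-bromo-3',4',5-trimethoxybiphenyl; 4 furan
Product: 7 rac-5-(3,4-dimethoxyphenyl)-7-methoxy-1,4-dihydro-1,4-epoxynaphthalene, via ortho-bromoaryllithium 5 (not isolated), via aryne 6 (not isolated)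
Conditions: LiTMP (1.5 equiv; from 2,2,6,6-tetramethylpiperidine, n-BuLi, THF, 0 °C), furan (15 equiv), THF, −78 °C → rt
Reagents that add atoms: lithium 2,2,6,6-tetramethylpiperidide, [Li+].CC1(C)CCCC(C)(C)[N-]1 (supplies only the lithium of 5; no reagent atom remains in 7)
Why: Bromine acidifies its single ortho hydrogen, C4a–H, which LiTMP abstracts to give aryllithium 5; on warming 5 expels LiBr and the resulting aryne 6 (C4a≡C8a) is intercepted by the large excess of furan before amide or aryllithium can add. The closest known reaction type is the aryne Diels–Alder reaction of benzynes generated from bromoarenes with hindered lithium amides and trapped by furan as 1,4-epoxy-1,4-dihydronaphthalenes. Ring A closes in a concerted, suprafacial [4+2] cycloaddition in which the furan α-carbons bond to C8a and C4a (new bonds C1–C8a and C4–C4a), giving a six-membered carbocycle spanned by the furan oxygen. The new stereocentres C1 and C4 are the bridgeheads: their cis relation is dictated by the one-atom oxygen bridge, nothing biases the two faces of the planar aryne, so 7 is racemic, and both centres are erased in step 3. The step needs site-selective metalation, which the substrate secures because the second position ortho to bromine is blocked by ring C, so only one aryne can arise, while lithiation beside a methoxy group is reversible through proton exchange with the free amine and is drained into the irreversible loss of LiBr. Furan is symmetric, so the cycloaddition itself raises no regiochemical question.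

Step 3
Reactants: 7 rac-5-(3,4-dimethoxyphenyl)-7-methoxy-1,4-dihydro-1,4-epoxynaphthalene
Product: 8 5-(3,4-dimethoxyphenyl)-7-methoxynaphthalen-1-ol (hydroxyl on C4 of the target numbering)
Conditions: TFA (2 equiv), CH2Cl2, 0 °C → rt
Reagents that add atoms: none
Why: Acid-catalysed isomerisation of a 1,4-epoxy-1,4-dihydronaphthalene to a 1-naphthol, in which the protonated bridge should ionise at C1–O because the C1 cation is allylic and para-methoxybenzylic (C6–OMe is para to C8a) whereas a C4 cation has that methoxy group meta, and loss of C4–H then aromatises ring A with the oxygen left on C4; any C1–OH isomer is removed by chromatography here.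

Step 4
Reactants: 8 5-(3,4-dimethoxyphenyl)-7-methoxynaphthalen-1-ol
Product: 9 {[5-(3,4-dimethoxyphenyl)-7-methoxynaphthalen-1-yl]oxy}triisopropylsilane
Conditions: TIPSCl, imidazole, DMF, rt
Reagents that add atoms: chlorotriisopropylsilane (TIPSCl), CC(C)[Si](Cl)(C(C)C)C(C)C
Why: Imidazole-promoted O-silylation of a phenol, where the bulky silyl group removes the acidic O–H before the iridium step, adds steric shielding at C3 and tolerates the later perborate and carbonate treatments.

Step 5
Reactants: 9 {[5-(3,4-dimethoxyphenyl)-7-methoxynaphthalen-1-yl]oxy}triisopropylsilane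
Product: 11 8-(3,4-dimethoxyphenyl)-6-methoxy-4-[(triisopropylsilyl)oxy]naphthalen-2-ol, via pinacol boronate 10 (not isolated)
Conditions: [Ir(cod)(OMe)]2 (2 mol %), dtbpy (4 mol %), B2pin2 (1.0 equiv), THF, 80 °C; then NaBO3·4H2O, THF/H2O, rt
Reagents that add atoms: bis(pinacolato)diboron, CC1(C)OB(OC1(C)C)B1OC(C)(C)C(C)(C)O1 (boryl group of 10); sodium perborate tetrahydrate NaBO3·4H2O, O.O.O.O.[Na+].[O-]OB=O (the C2 oxygen of 11)
Why: Sterically governed iridium-catalysed aromatic C–H borylation followed by perborate oxidation of the C–B bond in the same flask (the established borylation/oxidation route to phenols meta to an oxygen substituent) should hit C2–H, the only C–H of 9 lying between two C–H groups, since C3–H is ortho to OTIPS, C1–H is peri to ring C, C5–H and C7–H are flanked on both sides and every ring C hydrogen has an ortho methoxy or biaryl neighbour.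

Step 6
Reactants: 11 8-(3,4-dimethoxyphenyl)-6-methoxy-4-[(triisopropylsilyl)oxy]naphthalen-2-ol
Product: 12 {[5-(3,4-dimethoxyphenyl)-3,7-dimethoxynaphthalen-1-yl]oxy}triisopropylsilane
Conditions: MeI, K2CO3, acetone, 40 °C
Reagents that add atoms: iodomethane, CI
Why: Williamson ether synthesis on the only free phenol, with carbonate in acetone favouring O- over C-alkylation and leaving the hindered aryl TIPS ether untouched.

Step 7
Reactants: 12 {[5-(3,4-dimethoxyphenyl)-3,7-dimethoxynaphthalen-1-yl]oxy}triisopropylsilane
Product: 13 5-(3,4-dimethoxyphenyl)-3,7-dimethoxynaphthalen-1-ol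
Conditions: TBAF, AcOH, THF, 0 °C
Reagents that add atoms: none
Why: Fluoride-induced cleavage of an aryl silyl ether driven by the strong silicon–fluorine bond, with acetic acid buffering the naphtholate so that the electron-rich product is not oxidised by air before step 8.

Step 8
Reactants: 13 5-(3,4-dimethoxyphenyl)-3,7-dimethoxynaphthalen-1-ol
Product: 14 8-(3,4-dimethoxyphenyl)-2,6-dimethoxynaphthalene-1,4-dione (CNP0128574.0)
Conditions: (KSO3)2NO (2.5 equiv), KH2PO4 (aq), acetone/H2O, rt
Reagents that add atoms: potassium nitrosodisulfonate (KSO3)2NO, [K+].[K+].[O]N(S([O-])(=O)=O)S([O-])(=O)=O (the C1 oxygen)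
Why: Teuber oxidation, in which one equivalent of the nitroxide abstracts the phenolic hydrogen, a second couples through oxygen at the free para carbon C1 of the naphthoxyl radical and collapse of that adduct gives the C1 carbonyl, so the para-quinone forms with the C2 methoxy group already fixed next to C1.

Compound list
1 | 4-bromo-3-iodoanisole (1-bromo-2-iodo-4-methoxybenzene) | COc1ccc(Br)c(I)c1 | starting material
2 | (3,4-dimethoxyphenyl)boronic acid | COc1ccc(B(O)O)cc1OC | starting material
3 | 2-bromo-3',4',5-trimethoxybiphenyl | COc1ccc(Br)c(-c2ccc(OC)c(OC)c2)c1 | intermediate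
4 | furan | c1ccoc1 | starting material
5 | [2-bromo-3-(3,4-dimethoxyphenyl)-5-methoxyphenyl]lithium (formed in the flask) | COc1cc([Li])c(Br)c(-c2ccc(OC)c(OC)c2)c1 | intermediate
6 | 3-(3,4-dimethoxyphenyl)-5-methoxybenzyne (1,2-didehydrobenzene, formed in the flask) | COC1=CC#CC(c2ccc(OC)c(OC)c2)=C1 | intermediate
7 | rac-5-(3,4-dimethoxyphenyl)-7-methoxy-1,4-dihydro-1,4-epoxynaphthalene (bridgeheads cis through the oxygen bridge; one enantiomer drawn) | COc1cc(-c2ccc(OC)c(OC)c2)c2c(c1)[C@@H]1C=C[C@H]2O1 | intermediate
8 | 5-(3,4-dimethoxyphenyl)-7-methoxynaphthalen-1-ol | COc1cc(-c2ccc(OC)c(OC)c2)c2cccc(O)c2c1 | intermediate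
9 | {[5-(3,4-dimethoxyphenyl)-7-methoxynaphthalen-1-yl]oxy}triisopropylsilane | COc1cc(-c2ccc(OC)c(OC)c2)c2cccc(O[Si](C(C)C)(C(C)C)C(C)C)c2c1 | intermediate
10 | {[5-(3,4-dimethoxyphenyl)-7-methoxy-3-(4,4,5,5-tetramethyl-1,3,2-dioxaborolan-2-yl)naphthalen-1-yl]oxy}triisopropylsilane (formed in the flask) | CC1(C)OB(OC1(C)C)c1cc(O[Si](C(C)C)(C(C)C)C(C)C)c2cc(OC)cc(-c3ccc(OC)c(OC)c3)c2c1 | intermediate
11 | 8-(3,4-dimethoxyphenyl)-6-methoxy-4-[(triisopropylsilyl)oxy]naphthalen-2-ol | Oc1cc(O[Si](C(C)C)(C(C)C)C(C)C)c2cc(OC)cc(-c3ccc(OC)c(OC)c3)c2c1 | intermediate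
12 | {[5-(3,4-dimethoxyphenyl)-3,7-dimethoxynaphthalen-1-yl]oxy}triisopropylsilane | COc1cc(O[Si](C(C)C)(C(C)C)C(C)C)c2cc(OC)cc(-c3ccc(OC)c(OC)c3)c2c1 | intermediate
13 | 5-(3,4-dimethoxyphenyl)-3,7-dimethoxynaphthalen-1-ol | COc1cc(O)c2cc(OC)cc(-c3ccc(OC)c(OC)c3)c2c1 | intermediate
14 | 8-(3,4-dimethoxyphenyl)-2,6-dimethoxynaphthalene-1,4-dione (CNP0128574.0, achiral) | COC1=CC(=O)c2cc(OC)cc(-c3ccc(OC)c(OC)c3)c2C1=O | target

Total step count: 8. Longest linear sequence: 8 (1 → 14).

Steps most likely to fail

Step 2. Metalation may be incomplete or misdirected (lithiation beside methoxy groups or of furan itself), and the aryne may be captured by amide or aryllithium instead of furan. The fallback makes the aryne by halogen–lithium exchange instead of C–H deprotonation and postpones the biaryl coupling. It sets out from furan 4 and boronic acid 2.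
- Purchased 2,6-dibromo-4-methoxyaniline F1 is diazotised (NaNO2, H2SO4) to 2,6-dibromo-4-methoxybenzenediazonium hydrogensulfate F2.
- KI converts F2 into 1,3-dibromo-2-iodo-5-methoxybenzene F3.
- n-BuLi in toluene at −78 °C exchanges only iodine to give (2,6-dibromo-4-methoxyphenyl)lithium F4.
- Loss of LiBr from F4 gives 3-bromo-5-methoxybenzyne F5, which furan 4 traps as rac-5-bromo-7-methoxy-1,4-dihydro-1,4-epoxynaphthalene F6.
- TFA opens the bridge under the same methoxy control to 5-bromo-7-methoxynaphthalen-1-ol F7.
- Suzuki–Miyaura coupling of F7 with 2 is placed after bridge opening so that no arylpalladium species meets the strained alkene. It rejoins the route at 8.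

Step 5. Borylation may spread to ring C hydrogens next to a methoxy group, or turnover may be sluggish on the very electron-rich arene. The fallback installs the C2 oxygen by polar quinone chemistry. It sets out from 8.
- (KSO3)2NO oxidises 8 to 5-(3,4-dimethoxyphenyl)-7-methoxynaphthalene-1,4-dione F8.
- Oxidative conjugate amination (Me2NH, EtOH, air) should add at C2, the position β to the more electrophilic C4 carbonyl. The C1 carbonyl is deactivated as a vinylogous ester of C6–OMe and crowded by ring C. The product is 2-(dimethylamino)-8-(3,4-dimethoxyphenyl)-6-methoxynaphthalene-1,4-dione F9.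
- Aqueous HCl hydrolyses the vinylogous amide to 8-(3,4-dimethoxyphenyl)-2-hydroxy-6-methoxynaphthalene-1,4-dione F10.
- Acid-catalysed etherification of this vinylogous acid (MeOH, HCl) comes back to the route at 14.

Step 8. The bulky nitroxide may couple slowly at C1, which is crowded by ring C and C2–OMe, so that attack at C3 or dimerisation of the naphthoxyl radical takes over. The fallback brings the C1 heteroatom in with a slim electrophile and sets out from 13.
- Azo coupling with benzenediazonium chloride (aq NaOH, 0 °C) at the para carbon gives 5-(3,4-dimethoxyphenyl)-3,7-dimethoxy-4-[(E)-phenyldiazenyl]naphthalen-1-ol F11.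
- Na2S2O4 cleaves the azo link to 4-amino-5-(3,4-dimethoxyphenyl)-3,7-dimethoxynaphthalen-1-ol F12.
- FeCl3 in dilute HCl oxidises the aminonaphthol and hydrolyses the quinone imine, which comes back to the route at 14.

Further compounds
F1 | step 2 | 2,6-dibromo-4-methoxyaniline (purchased) | COc1cc(Br)c(N)c(Br)c1
F2 | step 2 | 2,6-dibromo-4-methoxybenzenediazonium hydrogensulfate (transient) | COc1cc(Br)c([N+]#N)c(Br)c1.OS([O-])(=O)=O
F3 | step 2 | 1,3-dibromo-2-iodo-5-methoxybenzene | COc1cc(Br)c(I)c(Br)c1
F4 | step 2 | (2,6-dibromo-4-methoxyphenyl)lithium (transient) | COc1cc(Br)c([Li])c(Br)c1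
F5 | step 2 | 3-bromo-5-methoxybenzyne (transient) | COC1=CC#CC(Br)=C1
F6 | step 2 | rac-5-bromo-7-methoxy-1,4-dihydro-1,4-epoxynaphthalene (one enantiomer drawn) | COc1cc(Br)c2c(c1)[C@@H]1C=C[C@H]2O1
F7 | step 2 | 5-bromo-7-methoxynaphthalen-1-ol | COc1cc(Br)c2cccc(O)c2c1
F8 | step 5 | 5-(3,4-dimethoxyphenyl)-7-methoxynaphthalene-1,4-dione | COc1cc(-c2ccc(OC)c(OC)c2)c2C(=O)C=CC(=O)c2c1
F9 | step 5 | 2-(dimethylamino)-8-(3,4-dimethoxyphenyl)-6-methoxynaphthalene-1,4-dione | CN(C)C1=CC(=O)c2cc(OC)cc(-c3ccc(OC)c(OC)c3)c2C1=O
F10 | step 5 | 8-(3,4-dimethoxyphenyl)-2-hydroxy-6-methoxynaphthalene-1,4-dione | OC1=CC(=O)c2cc(OC)cc(-c3ccc(OC)c(OC)c3)c2C1=O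
F11 | step 8 | 5-(3,4-dimethoxyphenyl)-3,7-dimethoxy-4-[(E)-phenyldiazenyl]naphthalen-1-ol | COc1cc(O)c2cc(OC)cc(-c3ccc(OC)c(OC)c3)c2c1/N=N/c1ccccc1
F12 | step 8 | 4-amino-5-(3,4-dimethoxyphenyl)-3,7-dimethoxynaphthalen-1-ol | COc1cc(O)c2cc(OC)cc(-c3ccc(OC)c(OC)c3)c2c1N
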